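**Remark:** Locants C1–C8a are those of the octahydronaphthalene core of the target (C1 dienoic acid chain, C2 butenyl, C3 methyl, C7 sulfate, C8 methyl; ring A = C1–C4, C4a, C8a; ring B = C4a–C8a). The target is taken in the free-acid form drawn; in practice it would be stored as a salt and liberated by the final acidification.

## Retrosynthetic overview

1. Target ⇒ hydroxy dienoate 25 (sulfation, saponification) ⇒ vinylogous HWE on a C1 aldehyde; the C7 carbinol comes from dissolving-metal reduction of a ring-B enone.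
2. Key disconnection C4–C4a: a 6-exo intramolecular Heck reaction of a (Z)-alkenyl iodide (C3=C4–I) onto the C4a=C5 alkene of a ring-B cyclohexene ketal closes ring A last and fixes the cis ring fusion.
3. The C1–C2 bond, both of its stereocentres and the (E)-butenyl group come from one Ireland–Claisen rearrangement of the ester of ring-B acetic acid 8 with dienol 14.
4. Ring B comes first, from (S)-carvone: Criegee degradation to an acetoxy enone, Mukaiyama–Michael addition/elimination (sets C8a, C8), then deconjugative ketalisation.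
5. Enabling feature: the ring-A alkene C3=C4 ends in a vinylic CH (C4) bonded directly to the ring-fusion carbon C4a, and the C7 oxygen lies two carbons from C5 in ring B. A C7 ketal can therefore hold the acceptor alkene at C4a=C5 and receive the Heck-transposed C5=C6 alkene as a masked enone.

Key step: step 11

## Route

Step 1
Reactants: 1 (S)-(+)-carvone
Product: 4 (5S)-5-acetoxy-2-methylcyclohex-2-en-1-one, via methoxy hydroperoxide 2 (not isolated), via peracetate 3 (not isolated)
Conditions: O3, CH2Cl2/MeOH, −78 °C; Ar purge; then Ac2O, Et3N, DMAP (cat.), CH2Cl2, 0 °C → rt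
Reagents that add atoms: ozone O=[O+][O-]; methanol CO; acetic anhydride CC(=O)OC(C)=O (acetyl retained in 3 only)
Why: Ozone cleaves only the electron-rich isopropenyl alkene (the enone alkene is electron-poor), methanol traps the carbonyl oxide as the α-methoxy hydroperoxide, and acetylation triggers a Criegee rearrangement in which the ring carbon migrates to oxygen with retention, so the (S) centre of carvone becomes the (S) acetoxy centre.

Step 2
Reactants: 4 (5S)-5-acetoxy-2-methylcyclohex-2-en-1-one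
Product: 6 methyl 2-[(1R,6R)-6-methyl-5-oxocyclohex-3-en-1-yl]acetate, via keto acetate 5 (not isolated)
Conditions: 1-(tert-butyldimethylsilyloxy)-1-methoxyethene, TiCl4, CH2Cl2, −78 °C; aq. NaHCO3; crude with DBU, CH2Cl2, 0 °C → rt
Reagents that add atoms: 1-(tert-butyldimethylsilyloxy)-1-methoxyethene COC(=C)O[Si](C)(C)C(C)(C)C
Why: Lewis-acid-promoted Mukaiyama–Michael addition of the ketene silyl acetal occurs at the enone β-carbon on the face anti to the C5 acetoxy group (axial attack trans to a 5-substituent, as with carvone-type and 5-oxygenated cyclohexenones), which sets C8a, and DBU then expels acetate by E1cB and equilibrates the α-methyl centre C8 to the more stable trans arrangement.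

Step 3
Reactants: 6 methyl 2-[(1R,6R)-6-methyl-5-oxocyclohex-3-en-1-yl]acetate
Product: 7 methyl 2-[(6R,7S)-6-methyl-1,4-dioxaspiro[4.5]dec-8-en-7-yl]acetate
Conditions: ethylene glycol, p-TsOH·H2O (cat.), benzene, reflux with azeotropic removal of water
Reagents that add atoms: ethylene glycol OCCO
Why: Acid-catalysed ketalisation of a cyclohex-2-enone with ethylene glycol runs through the dienol ether and under equilibrating conditions should give the β,γ-unsaturated dioxolane (the double-bond migration familiar from steroidal enones), which places the alkene at C4a=C5 next to C8a without touching a stereocentre.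

Step 4
Reactants: 7 methyl 2-[(6R,7S)-6-methyl-1,4-dioxaspiro[4.5]dec-8-en-7-yl]acetate
Product: 8 2-[(6R,7S)-6-methyl-1,4-dioxaspiro[4.5]dec-8-en-7-yl]acetic acid
Conditions: LiOH, THF/MeOH/H2O, rt; then 0.5 M HCl to pH 4, 0 °C
Reagents that add atoms: lithium hydroxide [Li+].[OH-]
Why: Ester saponification, in which the dioxolane is stable to hydroxide and to the brief, cold, weakly acidic work-up.

Step 5
Reactants: 9 prop-2-yn-1-ol
Product: 11 (Z)-3-iodo-2-methylprop-2-en-1-ol, via alkenylmagnesium alkoxide 10 (not isolated)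
Conditions: MeMgBr (2.3 equiv), CuI (10 mol%), THF, −10 °C → rt; then I2, THF, −10 °C; water
Reagents that add atoms: methylmagnesium bromide C[Mg]Br; iodine II
Why: Copper-catalysed carbomagnesiation of propargyl alcohol adds methyl and magnesium anti across the alkyne to give the oxygen-chelated (Z)-alkenylmagnesium, and iodinolysis with retention then gives the (Z)-iodoalkene.

Step 6
Reactants: 11 (Z)-3-iodo-2-methylprop-2-en-1-ol
Product: 12 (Z)-3-iodo-2-methylprop-2-enal
Conditions: MnO2 (activated, excess), CH2Cl2, rt, dark; used at once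
Reagents that add atoms: none
Why: Heterogeneous MnO2 oxidation is selective for allylic alcohols and neutral, so the (Z)-β-iodo enal should form without isomerisation of the alkene.

Step 7
Reactants: 12 (Z)-3-iodo-2-methylprop-2-enal
Product: 13 (3E,5Z)-6-iodo-3,5-dimethylhexa-3,5-dien-2-one
Conditions: 3-(triphenylphosphoranylidene)butan-2-one, toluene, 70 °C, dark
Reagents that add atoms: 3-(triphenylphosphoranylidene)butan-2-one CC(=O)C(C)=P(c1ccccc1)(c1ccccc1)c1ccccc1
Why: Wittig olefination with a stabilised acyl ylide gives the (E)-trisubstituted enone, and the (Z)-iodoalkene is untouched under these salt-free neutral conditions.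

Step 8
Reactants: 13 (3E,5Z)-6-iodo-3,5-dimethylhexa-3,5-dien-2-one
Product: 14 (2S,3E,5Z)-6-iodo-3,5-dimethylhexa-3,5-dien-2-ol
Conditions: (R)-2-methyl-CBS-oxazaborolidine (20 mol%), catecholborane, toluene, −78 °C; MeOH, then aq. NaOH
Reagents that add atoms: none
Why: Corey–Bakshi–Shibata reduction of the α-substituted enone, in which the alkenyl group acts as the large substituent, with the (R)-oxazaborolidine and catecholborane (1,2-selective, no hydroboration at −78 °C) sets the (S) carbinol centre.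

Step 9
Reactants: 8 2-[(6R,7S)-6-methyl-1,4-dioxaspiro[4.5]dec-8-en-7-yl]acetic acid; 14 (2S,3E,5Z)-6-iodo-3,5-dimethylhexa-3,5-dien-2-ol
Product: 15 (2S,3E,5Z)-6-iodo-3,5-dimethylhexa-3,5-dien-2-yl 2-[(6R,7S)-6-methyl-1,4-dioxaspiro[4.5]dec-8-en-7-yl]acetate
Conditions: DCC, DMAP (cat.), CH2Cl2, 0 °C → rt
Reagents that add atoms: none
Why: Carbodiimide/DMAP (Steglich) esterification acylates the secondary allylic alcohol under neutral conditions without ionising it and without touching the ketal.

Step 10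
Reactants: 15 (2S,3E,5Z)-6-iodo-3,5-dimethylhexa-3,5-dien-2-yl 2-[(6R,7S)-6-methyl-1,4-dioxaspiro[4.5]dec-8-en-7-yl]acetate
Product: 19 methyl (2S,3S,4E)-3-[(1Z)-1-iodoprop-1-en-2-yl]-4-methyl-2-[(6R,7S)-6-methyl-1,4-dioxaspiro[4.5]dec-8-en-7-yl]hex-4-enoate, via silyl ketene acetal 16 (not isolated), via trimethylsilyl ester 17 (not isolated), via carboxylic acid 18 (not isolated)
Conditions: LiN(iPr)2, THF/DMPU (4:1), −78 °C; TMSCl; −78 °C → rt, then 50 °C; aq. NaOH, then citric acid to pH 4; then TMSCHN2, toluene/MeOH, 0 °C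
Reagents that add atoms: chlorotrimethylsilane C[Si](C)(C)Cl (retained in 16 and 17 only); (trimethylsilyl)diazomethane C[Si](C)(C)C=[N+]=[N-]
Why: Ireland–Claisen rearrangement, in which enolisation in THF/DMPU gives the ketene acetal with the C8a substituent cis to the silyloxy group and the chair transition state with the carbinol methyl equatorial transfers the (S) carbinol chirality to C2, holds the C8a substituent equatorial to set C1 in the C1/C2 relationship of the target, and delivers the (E)-butenyl alkene, after which the silyl ester is hydrolysed and the acid methylated.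

Step 11
Reactants: 19 methyl (2S,3S,4E)-3-[(1Z)-1-iodoprop-1-en-2-yl]-4-methyl-2-[(6R,7S)-6-methyl-1,4-dioxaspiro[4.5]dec-8-en-7-yl]hex-4-enoate
Product: 20 methyl 2-[(E)-but-2-en-2-yl]-7,7-(ethylenedioxy)-3,8-dimethyl-1,2,4a,7,8,8a-hexahydronaphthalene-1-carboxylate (cis-fused; C1, C2, C4a, C8, C8a arranged as in 27)
Conditions: Pd(OAc)2 (10 mol%), PPh3 (30 mol%), Ag2CO3 (2 equiv), MeCN, 80 °C, degassed, dark
Reagents that add atoms: none
Why: Zerovalent palladium (from Pd(OAc)2/PPh3) inserts into the C4–I bond with retention of the (Z) geometry, the alkenylpalladium adds syn across C4a=C5 in a 6-exo-trig carbopalladation that forms C4–C4a, and syn β-hydride elimination towards C6 releases the diene while Ag2CO3 takes up iodide and suppresses Pd–H re-addition. The closest known reaction type is the intramolecular Heck cyclisation of alkenyl halides onto cyclohexenes, an established entry to cis-fused decalins. Ring A is closed in the 6-exo mode, and the only new stereocentre, C4a, is controlled by C8a: the three-atom tether C1–C2–C3 hanging from C8a can reach only the alkene face syn to the C8a–C1 bond, so H4a and H8a end cis, with the C1 ester and C2 butenyl groups equatorial in the chair-like transition state. The selectivities needed are 6-exo over 7-endo insertion (ring size), loss of a C6 hydrogen rather than H4a (H4a is anti to palladium after syn addition), and no migration of the new alkene, which the hydrogen-free ketal carbon C7 next to C6 and the silver salt should secure. The (Z)-iodide geometry, fixed in step 5 and carried through, is what lets C4 reach C4a with C3=C4 already in its final endocyclic position. The product holds C5=C6 as an allylic ketal, a masked enone that steps 13 and 14 turn into the C7 carbinol.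

Step 12
Reactants: 20 methyl 2-[(E)-but-2-en-2-yl]-7,7-(ethylenedioxy)-3,8-dimethyl-1,2,4a,7,8,8a-hexahydronaphthalene-1-carboxylate
Product: 21 [2-[(E)-but-2-en-2-yl]-7,7-(ethylenedioxy)-3,8-dimethyl-1,2,4a,7,8,8a-hexahydronaphthalen-1-yl]methanol (stereocentres as in 20)
Conditions: LiAlH4, Et2O, 0 °C; aq. NaOH work-up
Reagents that add atoms: none
Why: LiAlH4 reduces the ester to the primary alcohol and leaves the allylic ketal and the unconjugated alkenes alone.

Step 13
Reactants: 21 [2-[(E)-but-2-en-2-yl]-7,7-(ethylenedioxy)-3,8-dimethyl-1,2,4a,7,8,8a-hexahydronaphthalen-1-yl]methanol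
Product: 22 2-[(E)-but-2-en-2-yl]-1-(hydroxymethyl)-3,8-dimethyl-1,4a,8,8a-tetrahydronaphthalen-7(2H)-one (target locants; stereocentres as in 20)
Conditions: PPTS (cat.), acetone/H2O (10:1), rt
Reagents that add atoms: water O
Why: The allylic dioxolane hydrolyses under very mild acid through a stabilised allylic oxocarbenium ion, giving the conjugated C5=C6–C7=O enone before acid can enolise towards the doubly allylic C4a–H or the C8–H.

Step 14
Reactants: 22 2-[(E)-but-2-en-2-yl]-1-(hydroxymethyl)-3,8-dimethyl-1,4a,8,8a-tetrahydronaphthalen-7(2H)-one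
Product: 23 2-[(E)-but-2-en-2-yl]-1-(hydroxymethyl)-3,8-dimethyl-1,2,4a,5,6,7,8,8a-octahydronaphthalen-7-ol (target locants; all six stereocentres as in 27)
Conditions: Li (excess), NH3(l)/THF, EtOH, −78 → −33 °C; NH4Cl
Reagents that add atoms: none
Why: Dissolving-metal (Birch-type) reduction converts the enone into the C6/C7 enolate, which is protonated to the ketone and reduced further in the presence of ethanol under thermodynamic control, so the new C7 hydroxyl should take the equatorial position cis to the C8 methyl (a hydride would instead be steered by the 1,3-diaxial C8a–C1 bond), while the isolated trisubstituted alkenes are not reduced.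

Step 15
Reactants: 23 2-[(E)-but-2-en-2-yl]-1-(hydroxymethyl)-3,8-dimethyl-1,2,4a,5,6,7,8,8a-octahydronaphthalen-7-ol
Product: 24 2-[(E)-but-2-en-2-yl]-7-hydroxy-3,8-dimethyl-1,2,4a,5,6,7,8,8a-octahydronaphthalene-1-carbaldehyde (stereocentres as in 27)
Conditions: TEMPO (10 mol%), PhI(OAc)2 (1.1 equiv), CH2Cl2, rt
Reagents that add atoms: none
Why: Oxoammonium (TEMPO/PhI(OAc)2) oxidation is selective for the primary over the secondary alcohol and stops at the aldehyde under anhydrous, non-basic conditions, which protects the C1 stereocentre from epimerisation.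

Step 16
Reactants: 24 2-[(E)-but-2-en-2-yl]-7-hydroxy-3,8-dimethyl-1,2,4a,5,6,7,8,8a-octahydronaphthalene-1-carbaldehyde
Product: 25 ethyl (2E,4E)-5-[(1S,2S,4aS,7S,8R,8aR)-2-[(E)-but-2-en-2-yl]-7-hydroxy-3,8-dimethyl-1,2,4a,5,6,7,8,8a-octahydronaphthalen-1-yl]penta-2,4-dienoate
Conditions: ethyl (E)-4-(diethoxyphosphoryl)but-2-enoate (2.5 equiv), LiN(SiMe3)2 (2.4 equiv), THF, −78 → 0 °C; aq. NH4Cl
Reagents that add atoms: ethyl (E)-4-(diethoxyphosphoryl)but-2-enoate CCOC(=O)/C=C/CP(=O)(OCC)OCC
Why: Vinylogous Horner–Wadsworth–Emmons olefination with the lithiated 4-phosphonocrotonate should give the (2E,4E)-dienoate, and the free secondary hydroxyl only consumes extra base.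

Step 17
Reactants: 25 ethyl (2E,4E)-5-[(1S,2S,4aS,7S,8R,8aR)-2-[(E)-but-2-en-2-yl]-7-hydroxy-3,8-dimethyl-1,2,4a,5,6,7,8,8a-octahydronaphthalen-1-yl]penta-2,4-dienoate
Product: 26 ethyl (2E,4E)-5-[(1S,2S,4aS,7S,8R,8aR)-2-[(E)-but-2-en-2-yl]-3,8-dimethyl-7-(sulfooxy)-1,2,4a,5,6,7,8,8a-octahydronaphthalen-1-yl]penta-2,4-dienoate (handled as its pyridinium salt)
Conditions: SO3·pyridine (5 equiv), pyridine, rt
Reagents that add atoms: sulfur trioxide–pyridine complex O=S(=O)([O-])[n+]1ccccc1
Why: O-Sulfation of the secondary alcohol with the SO3–pyridine complex gives the sulfate monoester with retention at C7, because only the O–H bond is involved.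

Step 18
Reactants: 26 ethyl (2E,4E)-5-[(1S,2S,4aS,7S,8R,8aR)-2-[(E)-but-2-en-2-yl]-3,8-dimethyl-7-(sulfooxy)-1,2,4a,5,6,7,8,8a-octahydronaphthalen-1-yl]penta-2,4-dienoate
Product: 27 (2E,4E)-5-[(1S,2S,4aS,7S,8R,8aR)-2-[(E)-but-2-en-2-yl]-3,8-dimethyl-7-(sulfooxy)-1,2,4a,5,6,7,8,8a-octahydronaphthalen-1-yl]penta-2,4-dienoic acid
Conditions: LiOH (excess), THF/MeOH/H2O, rt; then cold 0.5 M HCl to pH 2, extraction with n-BuOH
Reagents that add atoms: lithium hydroxide [Li+].[OH-]
Why: Hydroxide saponifies the ethyl ester while the sulfate monoester anion resists hydroxide, and cold acidification liberates the diacid.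

## Compound list

1 | (S)-(+)-carvone, (5S)-2-methyl-5-(prop-1-en-2-yl)cyclohex-2-en-1-one | CC1=CC[C@H](C(C)=C)CC1=O | starting material
2 | (5S)-5-(1-hydroperoxy-1-methoxyethyl)-2-methylcyclohex-2-en-1-one (epimers at the peroxy carbon) | CC1=CC[C@H](C(C)(OC)OO)CC1=O | intermediate
3 | (5S)-5-[1-(acetylperoxy)-1-methoxyethyl]-2-methylcyclohex-2-en-1-one | CC1=CC[C@H](C(C)(OC)OOC(C)=O)CC1=O | intermediate
4 | (5S)-5-acetoxy-2-methylcyclohex-2-en-1-one | CC1=CC[C@H](OC(C)=O)CC1=O | intermediate
5 | methyl 2-[(1R,5S)-5-acetoxy-2-methyl-3-oxocyclohexyl]acetate (C2 epimers) | COC(=O)C[C@H]1C[C@H](OC(C)=O)CC(=O)C1C | intermediate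
6 | methyl 2-[(1R,6R)-6-methyl-5-oxocyclohex-3-en-1-yl]acetate | COC(=O)C[C@H]1CC=CC(=O)[C@@H]1C | intermediate
7 | methyl 2-[(6R,7S)-6-methyl-1,4-dioxaspiro[4.5]dec-8-en-7-yl]acetate | COC(=O)C[C@H]1C=CCC2(OCCO2)[C@@H]1C | intermediate
8 | 2-[(6R,7S)-6-methyl-1,4-dioxaspiro[4.5]dec-8-en-7-yl]acetic acid | OC(=O)C[C@H]1C=CCC2(OCCO2)[C@@H]1C | intermediate
9 | prop-2-yn-1-ol (propargyl alcohol) | C#CCO | starting material
10 | bromo[(Z)-3-(bromomagnesiooxy)-2-methylprop-1-en-1-yl]magnesium | Br[Mg]/C=C(/C)CO[Mg]Br | intermediate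
11 | (Z)-3-iodo-2-methylprop-2-en-1-ol | OC/C(C)=C\I | intermediate
12 | (Z)-3-iodo-2-methylprop-2-enal | O=C/C(C)=C\I | intermediate
13 | (3E,5Z)-6-iodo-3,5-dimethylhexa-3,5-dien-2-one | CC(=O)/C(C)=C/C(C)=C\I | intermediate
14 | (2S,3E,5Z)-6-iodo-3,5-dimethylhexa-3,5-dien-2-ol | C[C@H](O)/C(C)=C/C(C)=C\I | intermediate
15 | (2S,3E,5Z)-6-iodo-3,5-dimethylhexa-3,5-dien-2-yl 2-[(6R,7S)-6-methyl-1,4-dioxaspiro[4.5]dec-8-en-7-yl]acetate | C[C@H](OC(=O)C[C@H]1C=CCC2(OCCO2)[C@@H]1C)/C(C)=C/C(C)=C\I | intermediate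
16 | (Z)-O-trimethylsilyl ketene acetal of 15 (C8a substituent cis to OSiMe3) | C[C@H](O/C(O[Si](C)(C)C)=C/[C@H]1C=CCC2(OCCO2)[C@@H]1C)/C(C)=C/C(C)=C\I | intermediate
17 | trimethylsilyl ester of 18 | C/C=C(\C)[C@@H](/C(C)=C\I)[C@@H](C(=O)O[Si](C)(C)C)[C@H]1C=CCC2(OCCO2)[C@@H]1C | intermediate
18 | (2S,3S,4E)-3-[(1Z)-1-iodoprop-1-en-2-yl]-4-methyl-2-[(6R,7S)-6-methyl-1,4-dioxaspiro[4.5]dec-8-en-7-yl]hex-4-enoic acid | C/C=C(\C)[C@@H](/C(C)=C\I)[C@@H](C(=O)O)[C@H]1C=CCC2(OCCO2)[C@@H]1C | intermediate
19 | methyl (2S,3S,4E)-3-[(1Z)-1-iodoprop-1-en-2-yl]-4-methyl-2-[(6R,7S)-6-methyl-1,4-dioxaspiro[4.5]dec-8-en-7-yl]hex-4-enoate | C/C=C(\C)[C@@H](/C(C)=C\I)[C@@H](C(=O)OC)[C@H]1C=CCC2(OCCO2)[C@@H]1C | intermediate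
20 | methyl 2-[(E)-but-2-en-2-yl]-7,7-(ethylenedioxy)-3,8-dimethyl-1,2,4a,7,8,8a-hexahydronaphthalene-1-carboxylate (cis-fused; stereocentres arranged as in 27) | C/C=C(\C)[C@H]1C(C)=C[C@H]2C=CC3(OCCO3)[C@H](C)[C@H]2[C@@H]1C(=O)OC | intermediate
21 | [2-[(E)-but-2-en-2-yl]-7,7-(ethylenedioxy)-3,8-dimethyl-1,2,4a,7,8,8a-hexahydronaphthalen-1-yl]methanol (stereocentres as in 20) | C/C=C(\C)[C@H]1C(C)=C[C@H]2C=CC3(OCCO3)[C@H](C)[C@H]2[C@@H]1CO | intermediate
22 | 2-[(E)-but-2-en-2-yl]-1-(hydroxymethyl)-3,8-dimethyl-1,4a,8,8a-tetrahydronaphthalen-7(2H)-one (target locants; stereocentres as in 20) | C/C=C(\C)[C@H]1C(C)=C[C@H]2C=CC(=O)[C@H](C)[C@H]2[C@@H]1CO | intermediate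
23 | 2-[(E)-but-2-en-2-yl]-1-(hydroxymethyl)-3,8-dimethyl-1,2,4a,5,6,7,8,8a-octahydronaphthalen-7-ol (target locants; stereocentres as in 27) | C/C=C(\C)[C@H]1C(C)=C[C@H]2CC[C@H](O)[C@H](C)[C@H]2[C@@H]1CO | intermediate
24 | 2-[(E)-but-2-en-2-yl]-7-hydroxy-3,8-dimethyl-1,2,4a,5,6,7,8,8a-octahydronaphthalene-1-carbaldehyde (stereocentres as in 27) | C/C=C(\C)[C@H]1C(C)=C[C@H]2CC[C@H](O)[C@H](C)[C@H]2[C@@H]1C=O | intermediate
25 | ethyl (2E,4E)-5-[(1S,2S,4aS,7S,8R,8aR)-2-[(E)-but-2-en-2-yl]-7-hydroxy-3,8-dimethyl-1,2,4a,5,6,7,8,8a-octahydronaphthalen-1-yl]penta-2,4-dienoate | C/C=C(\C)[C@H]1C(C)=C[C@H]2CC[C@H](O)[C@H](C)[C@H]2[C@@H]1/C=C/C=C/C(=O)OCC | intermediate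
26 | ethyl (2E,4E)-5-[(1S,2S,4aS,7S,8R,8aR)-2-[(E)-but-2-en-2-yl]-3,8-dimethyl-7-(sulfooxy)-1,2,4a,5,6,7,8,8a-octahydronaphthalen-1-yl]penta-2,4-dienoate | C/C=C(\C)[C@H]1C(C)=C[C@H]2CC[C@H](OS(=O)(=O)O)[C@H](C)[C@H]2[C@@H]1/C=C/C=C/C(=O)OCC | intermediate
27 | (2E,4E)-5-[(1S,2S,4aS,7S,8R,8aR)-2-[(E)-but-2-en-2-yl]-3,8-dimethyl-7-(sulfooxy)-1,2,4a,5,6,7,8,8a-octahydronaphthalen-1-yl]penta-2,4-dienoic acid | C/C=C(\C)[C@H]1C(C)=C[C@H]2CC[C@H](OS(=O)(=O)O)[C@H](C)[C@H]2[C@@H]1/C=C/C=C/C(=O)O | target

## Step count and risks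

Total steps: 18. Longest linear sequence: 14 steps (steps 1–4, then 9–18).

**Step 3 (deconjugative ketalisation).** The double-bond migration may be incomplete, leaving a mixture of α,β- and β,γ-unsaturated ketals, or the glycol may add in conjugate fashion to the enone. The fallback sets out from 6 and moves the alkene by the classical dienol-ester route instead. Acid-catalysed enol acetylation (isopropenyl acetate, p-TsOH, reflux) should give the linear dienyl acetate methyl 2-[(1S,6R)-5-acetoxy-6-methylcyclohexa-2,4-dien-1-yl]acetate F1. NaBH4 in aqueous ethanol at 0 °C cleaves the enol ester, the dienolate is protonated kinetically at the α-carbon and the resulting β,γ-unsaturated ketone is reduced in the same flask to the homoallylic alcohol methyl 2-[(1S,6R)-5-hydroxy-6-methylcyclohex-2-en-1-yl]acetate F2 (carbinol epimers). Buffered oxidation with the periodinane 1,1,1-triacetoxy-1,1-dihydro-1,2-benziodoxol-3(1H)-one and pyridine gives the β,γ-unsaturated ketone methyl 2-[(1S,6R)-6-methyl-5-oxocyclohex-2-en-1-yl]acetate F3. Silyl-transfer ketalisation (1,2-bis(trimethylsilyloxy)ethane, cat. TMSOTf, CH2Cl2, −78 °C) does not move the alkene and returns the route at 7.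

**Step 10 (Ireland–Claisen rearrangement).** Imperfect control of the ketene acetal geometry, or partial leakage through a boat transition state, would erode the configuration at C1; C2 and the butenyl geometry do not depend on it. The fallback sets out from 15 and lets thermodynamics set C1 after ring closure. Enolisation with LiN(iPr)2 in THF alone (no DMPU) and TMSCl should give the opposite ketene acetal geometry cleanly, and rearrangement and methylation then give the C1 epimer, methyl (2R,3S,4E)-3-[(1Z)-1-iodoprop-1-en-2-yl]-4-methyl-2-[(6R,7S)-6-methyl-1,4-dioxaspiro[4.5]dec-8-en-7-yl]hex-4-enoate F4. Heck cyclisation under the conditions of step 11 (the cis fusion is dictated by C8a, not C1) gives the C1 epimer of 20, F5, whose ester sits axial and syn to C5. Equilibration α to the ester (NaOMe, MeOH, 50 °C) should move it to the equatorial position and return the route at 20.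

**Step 14 (dissolving-metal reduction).** The protonation that fixes C7 may not follow thermodynamic control, or the metal may over-reduce or isomerise the substrate through the doubly allylic C4a–H. The fallback sets out from 22 and separates the two reductions. Conjugate reduction with [(Ph3P)CuH]6 in benzene gives the saturated hydroxy ketone 2-[(E)-but-2-en-2-yl]-1-(hydroxymethyl)-3,8-dimethyl-1,4a,5,6,8,8a-hexahydronaphthalen-7(2H)-one F6. NaBH4 reduction gives the diol as a mixture that may be rich in the C7 epimer of 23, F7. Meerwein–Ponndorf–Verley/Oppenauer equilibration (Al(OiPr)3, iPrOH, trace acetone, reflux) then epimerises the carbinol through the ketone to the equatorial alcohol and returns the route at 23.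

## Further compounds

F1 | step 3 | methyl 2-[(1S,6R)-5-acetoxy-6-methylcyclohexa-2,4-dien-1-yl]acetate | COC(=O)C[C@H]1C=CC=C(OC(C)=O)[C@@H]1C
F2 | step 3 | methyl 2-[(1S,6R)-5-hydroxy-6-methylcyclohex-2-en-1-yl]acetate (carbinol epimers) | COC(=O)C[C@H]1C=CCC(O)[C@@H]1C
F3 | step 3 | methyl 2-[(1S,6R)-6-methyl-5-oxocyclohex-2-en-1-yl]acetate | COC(=O)C[C@H]1C=CCC(=O)[C@@H]1C
F4 | step 10 | methyl (2R,3S,4E)-3-[(1Z)-1-iodoprop-1-en-2-yl]-4-methyl-2-[(6R,7S)-6-methyl-1,4-dioxaspiro[4.5]dec-8-en-7-yl]hex-4-enoate | C/C=C(\C)[C@@H](/C(C)=C\I)[C@H](C(=O)OC)[C@H]1C=CCC2(OCCO2)[C@@H]1C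
F5 | step 10 | C1 epimer of 20 | C/C=C(\C)[C@H]1C(C)=C[C@H]2C=CC3(OCCO3)[C@H](C)[C@H]2[C@H]1C(=O)OC
F6 | step 14 | 2-[(E)-but-2-en-2-yl]-1-(hydroxymethyl)-3,8-dimethyl-1,4a,5,6,8,8a-hexahydronaphthalen-7(2H)-one (stereocentres as in 22) | C/C=C(\C)[C@H]1C(C)=C[C@H]2CCC(=O)[C@H](C)[C@H]2[C@@H]1CO
F7 | step 14 | C7 epimer of 23 | C/C=C(\C)[C@H]1C(C)=C[C@H]2CC[C@@H](O)[C@H](C)[C@H]2[C@@H]1CO
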